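The earlier runs and the new flask were computed on assumed constants; noise was put on by code.

The ratio of target to side product A late in a run is what two rates of gain leave behind as they die away, so I follow those rates in this closed flask.

the same everywhere: substrate 0.011 M; partner 0.0121 M

| charge | remark | time |
|---|---|---|
| epsilon | the very flask that is asked about, followed so far |  |
| flask |  | 12 h |

epsilon run (percent of the substrate charged)

| time / h | target / % | side product A / % | substrate / % |
|---|---|---|---|
| 0.200 | 2.8 | 40.6 | 31.1 |
| 0.500 | 7.8 | 63.1 | 6.7 |
| 1.00 | 10.0 | 70.5 | 0.8 |
| 1.50 | 10.8 | 70.6 | 0.6 |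
| 2.00 | 10.8 | 70.8 | 0 |
| 3.00 | 10.3 | 71.3 | 0 |
| 4.00 | 10.4 | 71.6 | 0.3 |

(scatter of a reading: 0.3 percentage points)



- ratio of target to side product A at 80 s
- ratio of target to side product A at 30 min
- ratio of target to side product A at 12 h
- which of target and side product A there is more of at 12 h

1. Let g be a product's gain per hour, as a fraction of the substrate charged, read between readings of the epsilon run, which is this flask followed so far. From 0.200 h to 0.500 h, g is 0.750 /h for side product A and 0.167 /h for target.

2. From 0.500 h to 1.00 h, g of side product A is lower by a factor 5.07 and g of target by a factor 3.79. Over the same readings, substrate falls by a factor 4.64, then 8.38, and it reads 0% at 2.00 h. I take this fast loss of substrate as the slowing.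

3. From 1.50 h to 4.00 h, g of side product A reads 0.00400 /h, so the accumulated slowing reads as a factor 188. Side product A changes by 1 percentage point and target by −0.4 points, against a scatter of 0.3 points in each reading. I read no firm trend and expect none up to 12 h.

4. So I carry the end ratio S, the selectivity factor: target over side product A, each summed over the readings from 2.00 h to 4.00 h. It reads 0.147, and that is my figure for 12 h.

5. The forecast gives 0.011 (0.006 to 0.02) at 80 s and 0.124 (0.116 to 0.132) at 30 min. At 12 h it gives 0.13 (0.095 to 0.155), with side product A ahead. It calls the late drift “marginal but suggests slow” leakage of target into side product A, so its ratio is lower than mine.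

6. The flask gives 0.00816 at 80 s, 0.124 at 30 min and 0.145 at 12 h, with side product A ahead.

    substrate ⇌ intermediate A (K = 1.41, k = 0.00147 /s)
    intermediate A → intermediate C (k = 8.09 × 10⁻⁴ /s)
    substrate + partner ⇌ intermediate B (K = 180 /M, k = 0.0342 /M/s)
    intermediate A → side product A (k = 0.00557 /s)
    intermediate B → side product B (k = 6.19 × 10⁻⁴ /s)
    intermediate C → target (k = 0.00207 /s)

Far beyond 12 h the ratio in this flask stands at 0.145. Here S times the 71.3% of side product A gives 10.5% of target, and the flask holds 10.4%. A neighbour flask with 0.0073 M of partner ends at 77.0% of side product A, for which S gives 11.3% of target, and that neighbour flask holds 11.2%.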